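A small charge of reagent, less than the substrate, waits in the second phase, and two people dispute what stands at the end of this flask.

substrate 0.20 M; reagent in the second phase 0.160 M; time 80 min; volume of the second phase over the first 1.0

    reagent in the reaction phase ⇌ reagent in the second phase, rate k1*([reagent in the reaction phase] - [reagent in the second phase]/K1) per volume of the first phase (K1 = 0.94, k1 = 2.0 × 10⁻⁴ s⁻¹)
    substrate + reagent in the reaction phase → target (k2 = 0.0027 L mol⁻¹ s⁻¹)
    target ⇌ product in the second phase, rate k3*([target] - [product in the second phase]/K3) per volume of the first phase (K3 = 0.81, k3 = 0.0025 s⁻¹)
    target → decomposed product (k4 = 4.2 × 10⁻⁵ s⁻¹)
    substrate + target → side product (k5 = 0.0035 L mol⁻¹ s⁻¹)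

- percent here means substrate units held: one side product counts as two
- what is said of target includes product in the second phase
- in the second phase: reagent in the second phase, product in the second phase; everything else is in the first
- charges count per volume of the first phase; a concentration in a rate is the amount of a species over the volume of its own phase; every rate counts per litre of the first phase
- run time (flask): 80 min

1. target and product in the second phase together at 80 min, in percent of the substrate charged
2. part of the substrate charged that has reacted at 80 min

I reckon both sides with means in place of curves, and they share the supply. With substrate as charged, reagent in the reaction phase climbs over a lag of 22.5 min. Taking reagent in the second phase at 0.7 of its charge on average, it then levels near 0.0322 M.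

The first person holds that target, once made, stays. The reaction with substrate over the run less the lag then makes 0.0600 M, which is 30.0 % of the substrate charged.

The second person holds that target is lost to side product. Target crosses between the phases within 2.98 min, shorter than the run, so a share of 55.2 % sits in the first phase. Decomposition is set aside, its half-life on target being longer than that of the side reaction. Making and loss both scale with substrate, so substrate cancels from their balance. What remains is 1.40, the balance ratio: target in both phases over reagent in the reaction phase at which the side reaction takes what is made.

The balance therefore lies at 0.0450 M, or 22.5 % of the charge, and is approached with a time constant of 43.1 min. After the lag this gives 16.6 % of target. Each target lost takes one more substrate with it, so I reckon 43.4 % reacted.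

The forecast, lower on target than this, gives 15.2 % (13.5 % to 17 %) and 39.5 % reacted (35 % to 44 %), holding that “the reaction with substrate eats nearly half of what forms”.

The flask gives 14.4 % of target with 39.1 % reacted, which goes with the second person. The first view has its region with the side reaction struck out, where the flask gives 26.9 %. At 80.0 min the flask reads 0.0311 M of reagent in the reaction phase, so the balance ratio puts the balance at 21.7 % of the charge, above what stands. Left until 3.0 h, the flask reads 0.0267 M, the balance falls to 18.7 %, and target stands at 16.3 %.

The constants used here stand for no real mixture, and the outcome is calculated.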